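Retrosynthesis: the two ring-carbon–CH2 bonds at C3 and C5 of the central butyrylphloroglucinol ring B are cut, each bridge carbon staying on its outer ring as a dimethylaminomethyl group. Ring B is then a twofold carbon nucleophile, ring A a latent methylene triketone and ring C a latent ortho-quinone methide.
Enabling feature: ring B has two equivalent free ring carbons, each flanked by two hydroxyls, whereas the gem-dimethyl triketone ring A and the aspidinol ring C each have exactly one free ring carbon. The acidic triketone should release its electrophile much more easily than the phenol.
Ring A comes from phloroglucinol (C-acylation, dearomatising gem-dimethylation, Mannich reaction); ring C comes from 2-methylphloroglucinol (C-acylation, O-methylation para to the ketone, Mannich reaction).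
Forward order: no ring is built, since all three six-membered rings are carried through from the phenols. The chain is joined ring A–CH2–ring B first near room temperature, then ring B–CH2–ring C at about 100 °C in the same flask.
Stereochemistry: none has to be set; the target has no stereocentre and no stereogenic double bond.

Key step: step 7

Remark: ring A is a tautomeric β-triketone and is drawn throughout as the enol shown in the target; Mannich bases are drawn neutral, although 6 is expected to exist as an internal salt (ammonium enolate).

Step 1
Reactants: 1 phloroglucinol; 2 butyryl chloride
Product: 3 butyrylphloroglucinol [1-(2,4,6-trihydroxyphenyl)butan-1-one]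
Conditions: AlCl3 (4 equiv), PhNO2/CH2Cl2, 0 to 45 °C; then ice/aq. HCl
Reagents that add atoms: none
Why: Friedel–Crafts C-acylation of a highly activated, threefold-symmetric ring, in which the first acyl group, held as its aluminium chelate, deactivates the ring towards a second acylation and any O-acylated material should undergo Fries rearrangement under the same conditions.

Step 2
Reactants: 3 butyrylphloroglucinol
Product: 4 butyrylfilicinic acid [2-butanoyl-3,5-dihydroxy-4,4-dimethylcyclohexa-2,5-dien-1-one]
Conditions: NaOMe (3.0 equiv), MeI (2.2 equiv), MeOH, 0 °C to rt; then aq. HCl
Reagents that add atoms: iodomethane, CI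
Why: Base-mediated dearomatising C,C-dimethylation of an acylphloroglucinol, the standard entry to acylfilicinic acids, in which the first methyl group makes its own ring carbon the preferred site of the second alkylation and the resulting strongly acidic triketone enolate is less prone to further alkylation, so that under limited methyl iodide the gem-dimethyl compound should be the main product, to be separated from mono- and trimethylated by-products by chromatography.

Step 3
Reactants: 4 butyrylfilicinic acid; 5 dimethylmethyleneiminium iodide
Product: 6 Mannich base of ring A [2-butanoyl-6-[(dimethylamino)methyl]-3,5-dihydroxy-4,4-dimethylcyclohexa-2,5-dien-1-one]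
Conditions: 5 (1.5 equiv), MeCN, −20 to 0 °C, 4 added slowly; then aq. NaHCO3 (1.0 equiv), 0 °C
Reagents that add atoms: none
Why: Mannich aminomethylation of the single free ring carbon of the triketone enol by the preformed iminium salt, run with the iminium salt in excess and without base until 4 is consumed so that the product cannot eliminate and alkylate unreacted 4, after which one equivalent of NaHCO3 should release 6 as a zwitterion that is kept cold and used directly.

Step 4
Reactants: 7 2-methylphloroglucinol; 2 butyryl chloride
Product: 8 3-methylbutyrylphloroglucinol [1-(2,4,6-trihydroxy-3-methylphenyl)butan-1-one]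
Conditions: AlCl3 (4 equiv), PhNO2/CH2Cl2, 0 to 45 °C; then ice/aq. HCl
Reagents that add atoms: none
Why: Friedel–Crafts C-acylation in which the two free ring carbons of 7 are equivalent by symmetry, so only one monoacyl product is possible and the ketone deactivates the ring towards a second acylation.

Step 5
Reactants: 8 3-methylbutyrylphloroglucinol
Product: 9 aspidinol [1-(2,6-dihydroxy-4-methoxy-3-methylphenyl)butan-1-one]
Conditions: Me2SO4 (1.0 equiv), K2CO3 (1.0 equiv), acetone, rt to 40 °C
Reagents that add atoms: dimethyl sulfate, COS(=O)(=O)OC
Why: Williamson-type mono-O-methylation with one equivalent each of base and alkylating agent, in which the hydroxyl para to the ketone is the most acidic and is not hydrogen-bonded to the carbonyl group, whereas the two ortho hydroxyls are deactivated by chelation and shielded by the acyl group, as is usual for 2,4,6-trihydroxyaryl ketones.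

Step 6
Reactants: 9 aspidinol; 5 dimethylmethyleneiminium iodide
Product: 10 Mannich base of ring C [1-{3-[(dimethylamino)methyl]-2,6-dihydroxy-4-methoxy-5-methylphenyl}butan-1-one]
Conditions: 5 (1.2 equiv), K2CO3 (1.2 equiv), CH2Cl2, 0 °C to rt
Reagents that add atoms: none
Why: Mannich aminomethylation (electrophilic aromatic substitution by the iminium ion) at the only unsubstituted ring carbon of an electron-rich phenol, ortho to a free hydroxyl, a well-established reaction of phenols with this iminium salt.

Step 7
Reactants: 3 butyrylphloroglucinol; 6 Mannich base of ring A; 10 Mannich base of ring C
Product: 14 target CNP0242491.0, via methylene triketone 11 (not isolated), via ring A-CH2-ring B dimer 12 (not isolated), via ortho-quinone methide 13 (not isolated)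
Conditions: 1,4-dioxane, 6 (1.0 equiv) added in portions to 3 (1.15 equiv), 25–40 °C; then 10 (1.2 equiv), 100 °C, N2 sweep; then 1 M HCl
Reagents that add atoms: none
Why: Proposed new method: near room temperature zwitterion 6 should lose dimethylamine by an E1cB process to give the cross-conjugated methylene triketone 11, which one of the two equivalent ring carbons (C3/C5) of 3 attacks in a Michael-type Friedel–Crafts alkylation, and rearomatisation of ring B gives 12 as the dimethylammonium enolate of ring A; at about 100 °C the phenolic Mannich base 10 then expels dimethylamine to give ortho-quinone methide 13, which the last free ring carbon of ring B in 12 captures by the same addition–tautomerisation sequence, and acid releases 14. The closest known reaction type is the stepwise methylene bridging of acylphloroglucinols and acylfilicinic acids through isolated Mannich bases or ortho-quinone methides, together with the base-induced methylene exchange between such rings; running two different unions in a fixed order in one flask is the untested part. Only the two ring-carbon–CH2 bonds at C3 and C5 of ring B are formed, no ring closes and no stereocentre arises. The step needs the mixed A–B–C sequence in preference to A–B–A and C–B–C: the first should be disfavoured because 6 is added in portions to an excess of 3, whose two free carbons are unhindered, while ring B of 12 has one hindered free carbon and is hydrogen-bonded to the anionic ring A that holds the released amine, and the second because 13 is generated only at a temperature reached after 6 is consumed. Regiochemistry is fixed, since rings A and C have no free ring carbon left and 12 has exactly one.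

Compound list
1 | phloroglucinol (benzene-1,3,5-triol) | Oc1cc(O)cc(O)c1 | starting material
2 | butyryl chloride (butanoyl chloride) | CCCC(=O)Cl | starting material
3 | butyrylphloroglucinol, 1-(2,4,6-trihydroxyphenyl)butan-1-one (ring B) | CCCC(=O)c1c(O)cc(O)cc1O | intermediate
4 | butyrylfilicinic acid, 2-butanoyl-3,5-dihydroxy-4,4-dimethylcyclohexa-2,5-dien-1-one (ring A) | CCCC(=O)C1=C(O)C(C)(C)C(O)=CC1=O | intermediate
5 | dimethylmethyleneiminium iodide (N,N-dimethylmethaniminium iodide) | C=[N+](C)C.[I-] | starting material
6 | Mannich base of ring A, 2-butanoyl-6-[(dimethylamino)methyl]-3,5-dihydroxy-4,4-dimethylcyclohexa-2,5-dien-1-one (internal salt) | CCCC(=O)C1=C(O)C(C)(C)C(O)=C(CN(C)C)C1=O | intermediate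
7 | 2-methylphloroglucinol (2-methylbenzene-1,3,5-triol) | Cc1c(O)cc(O)cc1O | starting material
8 | 3-methylbutyrylphloroglucinol, 1-(2,4,6-trihydroxy-3-methylphenyl)butan-1-one | CCCC(=O)c1c(O)cc(O)c(C)c1O | intermediate
9 | aspidinol, 1-(2,6-dihydroxy-4-methoxy-3-methylphenyl)butan-1-one (ring C) | CCCC(=O)c1c(O)cc(OC)c(C)c1O | intermediate
10 | Mannich base of ring C, 1-{3-[(dimethylamino)methyl]-2,6-dihydroxy-4-methoxy-5-methylphenyl}butan-1-one | CCCC(=O)c1c(O)c(CN(C)C)c(OC)c(C)c1O | intermediate
11 | methylene triketone, 2-butanoyl-3-hydroxy-4,4-dimethyl-6-methylidenecyclohex-2-ene-1,5-dione (not isolated) | CCCC(=O)C1=C(O)C(C)(C)C(=O)C(=C)C1=O | intermediate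
12 | ring A–CH2–ring B dimer, 2-butanoyl-6-(3-butanoyl-2,4,6-trihydroxybenzyl)-3,5-dihydroxy-4,4-dimethylcyclohexa-2,5-dien-1-one (formed as its dimethylammonium enolate, not isolated) | CCCC(=O)C1=C(O)C(C)(C)C(O)=C(Cc2c(O)cc(O)c(C(=O)CCC)c2O)C1=O | intermediate
13 | ortho-quinone methide of ring C, 2-butanoyl-3-hydroxy-5-methoxy-4-methyl-6-methylidenecyclohexa-2,4-dien-1-one (not isolated) | CCCC(=O)C1=C(O)C(C)=C(OC)C(=C)C1=O | intermediate
14 | target CNP0242491.0, 2-butanoyl-6-[3-butanoyl-5-(3-butanoyl-2,4-dihydroxy-6-methoxy-5-methylbenzyl)-2,4,6-trihydroxybenzyl]-3,5-dihydroxy-4,4-dimethylcyclohexa-2,5-dien-1-one | CCCC(=O)C1=C(O)C(C)(C)C(O)=C(Cc2c(O)c(Cc3c(O)c(C(=O)CCC)c(O)c(C)c3OC)c(O)c(C(=O)CCC)c2O)C1=O | target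

Total step count: 7.
Longest linear sequence: 4 steps (steps 1, 2, 3 and 7; the ring C branch, steps 4, 5, 6 and 7, is equally long).

Steps most likely to fail

Step 7. The intended order of bond formation may be lost: ring B of 12 may add to a second methylene triketone before the heating phase, or at 100 °C the amine may reverse and re-form the first bridge, so that the methylene groups are redistributed and symmetric dimers and trimers form beside the mixed compound. The fallback separates the two unions, inverts their order and relies only on the known alkylation of a phloroglucinol ring carbon by an isolated Mannich base. It sets out from 10 and 3: 10 is heated in dioxane at 100 °C with a threefold excess of 3 (the excess suppresses double alkylation of ring B and is recovered) to give the methylene-bridged ring B–ring C dimer 1-[3-(3-butanoyl-2,4,6-trihydroxybenzyl)-2,6-dihydroxy-4-methoxy-5-methylphenyl]butan-1-one F1, which is purified. F1 has a single free ring carbon and no ring that can be alkylated twice; it is treated in a separate flask with 6 in dioxane at 25–40 °C and then with acid, and the fallback comes back to the route at 14.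

Step 3. The zwitterion may lose dimethylamine during its formation or isolation, and the methylene triketone so released may be captured by 4 that is still present, so that self-condensation to the symmetric methylene-bridged dimer of ring A takes the place of 6. The fallback introduces the bridge carbon without an isolated Mannich base, by the classical formaldehyde–alkali condensation of an acylfilicinic acid with an acylphloroglucinol. It sets out from 4 and 3: 4, a threefold excess of 3 and one equivalent of aqueous formaldehyde are combined in dilute aqueous KOH at 0 °C for a short time and acidified, and the mixed dimer is separated by chromatography from symmetric dimers and recovered 3. The fallback comes back to the route at 12, which is then heated with 10 in dioxane as in the second phase of step 7. No compound outside the compound list is made on this path (F0).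

Step 5. Discrimination among the three hydroxyls may be insufficient and alkylation may run on, so that isomeric monoethers and diethers form and the desired monoether is hard to isolate. The fallback fixes the ether pattern by methylating all three oxygens and then removing two of the methyl groups under chelation control. It sets out from 7: exhaustive O-methylation (dimethyl sulfate in excess, K2CO3, acetone, reflux) gives 2,4,6-trimethoxytoluene F2. Friedel–Crafts acylation of F2 with 2 (AlCl3, CH2Cl2, 0 °C) at one of its two equivalent ring carbons gives 1-(2,4,6-trimethoxy-3-methylphenyl)butan-1-one F3. AlCl3 in excess in chlorobenzene at 80 °C should then cleave the two methyl ethers ortho to the ketone through the aluminium chelate, while the para methoxy group, which cannot chelate, is retained. The fallback comes back to the route at 9.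

Further compounds
F1 | step 7 | ring B–CH2–ring C dimer, 1-[3-(3-butanoyl-2,4,6-trihydroxybenzyl)-2,6-dihydroxy-4-methoxy-5-methylphenyl]butan-1-one | CCCC(=O)c1c(O)cc(O)c(Cc2c(O)c(C(=O)CCC)c(O)c(C)c2OC)c1O
F0 | step 3 | none | none
F2 | step 5 | 2,4,6-trimethoxytoluene | Cc1c(OC)cc(OC)cc1OC
F3 | step 5 | 1-(2,4,6-trimethoxy-3-methylphenyl)butan-1-one | CCCC(=O)c1c(OC)cc(OC)c(C)c1OC
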